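**Plan**

- Retrosynthesis: the 3'-O–benzyl bond is cut first, then O1–C2 of ring C, which opens the pyranone to an ortho-hydroxyaryl ynone. C4–C4a and C8a–O1 are then cut together to give 3,4,5,6-tetramethoxybenzyne and an arylpropiolic acid, and the C2–C1' bond is cut to an aryl iodide and propiolic acid.
- Enabling feature: in ring A, C4a and C8a each have a methoxylated neighbour (C5, C8) followed by a methoxylated carbon (C6, C7). The aryne is therefore symmetric, and O1 and the C4 acyl carbon can enter at either end with the same result.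
- Forward: the ring A aryne precursor 8 is made from 1,2,3,4-tetramethoxybenzene (3 steps) and the ring B acid 16 from 2-hydroxy-3,4-dimethoxybenzaldehyde (5 steps). The insertion joins rings A and B through the C4–C3–C2 chain without closing a ring, ring C then closes by amine-mediated 6-endo cyclisation, and debenzylation ends the route.
- Stereochemistry: the target has no stereocentre and no configured double bond, so nothing has to be set or protected.

Key step: step 9

Remark: compounds 1, 9 and 15 are taken as commercial. Ring B starts from 9 because its benzyl ether can be iodinated at a phenol stage where only one ring position is ortho to a free hydroxyl. A benzyl ether made from 1,2,4-trimethoxybenzene would offer two positions of nearly equal reactivity.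

**Route**

Step 1
Reactants: 1 1,2,3,4-tetramethoxybenzene
Product: 4 2,3,4,5-tetramethoxyphenol, via (2,3,4,5-tetramethoxyphenyl)lithium 2 (not isolated), via dimethyl (2,3,4,5-tetramethoxyphenyl)boronate 3 (not isolated)
Conditions: n-BuLi, TMEDA, THF, 0 °C to rt; B(OMe)3, −78 °C to rt; AcOH, 30% aq. H2O2, 0 °C to rt
Reagents that add atoms: hydrogen peroxide, OO
Why: Directed ortho-metalation at the ring position next to an outer methoxy group (the two ring hydrogens are equivalent), borylation of the aryllithium and oxidation of C–B to C–O is a standard lithiation–borylation–oxidation sequence from anisoles to phenols.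

Step 2
Reactants: 4 2,3,4,5-tetramethoxyphenol
Product: 5 2-bromo-3,4,5,6-tetramethoxyphenol
Conditions: NBS, CH2Cl2, −78 to 0 °C, dark
Reagents that add atoms: N-bromosuccinimide, O=C1CCC(=O)N1Br
Why: Electrophilic aromatic bromination can only take place at the single unsubstituted ring carbon, which is ortho to the hydroxyl and strongly activated, and the low temperature should hold back oxidation of the phenol.

Step 3
Reactants: 5 2-bromo-3,4,5,6-tetramethoxyphenol
Product: 8 2,3,4,5-tetramethoxy-6-(trimethylsilyl)phenyl trifluoromethanesulfonate, via (2-bromo-3,4,5,6-tetramethoxyphenoxy)trimethylsilane 6 (not isolated), via lithium 2,3,4,5-tetramethoxy-6-(trimethylsilyl)phenoxide 7 (not isolated)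
Conditions: HMDS, THF, 70 °C, then evaporate; n-BuLi, THF, −100 to −80 °C; Tf2O, −100 to −80 °C; cold aq. NaHCO3
Reagents that add atoms: hexamethyldisilazane, C[Si](C)(C)N[Si](C)(C)C; trifluoromethanesulfonic anhydride, O=S(=O)(OS(=O)(=O)C(F)(F)F)C(F)(F)F
Why: O-Silylation, bromine–lithium exchange and anionic 1,3 O→C silyl migration (retro-Brook rearrangement) place the silyl group ortho to a lithium phenoxide, which triflic anhydride sulfonylates in the usual one-flask conversion of ortho-bromophenols into ortho-silylaryl triflates.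

Step 4
Reactants: 9 2-hydroxy-3,4-dimethoxybenzaldehyde
Product: 10 2-(benzyloxy)-3,4-dimethoxybenzaldehyde
Conditions: BnBr, K2CO3, DMF, 60 °C
Reagents that add atoms: benzyl bromide, BrCc1ccccc1
Why: Williamson etherification masks the oxygen that becomes the 3'-hydroxyl with a group that should survive peracid, base, fluoride and palladium(0) and is removable by hydrogenolysis.

Step 5
Reactants: 10 2-(benzyloxy)-3,4-dimethoxybenzaldehyde
Product: 12 2-(benzyloxy)-3,4-dimethoxyphenol, via 2-(benzyloxy)-3,4-dimethoxyphenyl formate 11 (not isolated)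
Conditions: mCPBA, CH2Cl2, 0 °C to rt; then KOH, MeOH/H2O, rt; acidify
Reagents that add atoms: 3-chloroperoxybenzoic acid, OOC(=O)c1cccc(Cl)c1
Why: Baeyer–Villiger (Dakin-type) oxidation, in which the aryl group carrying ortho and para alkoxy donors migrates in preference to hydrogen, followed by saponification of the formate to the phenol.

Step 6
Reactants: 12 2-(benzyloxy)-3,4-dimethoxyphenol
Product: 13 2-(benzyloxy)-6-iodo-3,4-dimethoxyphenol
Conditions: NIS, MeCN, 0 °C, dark
Reagents that add atoms: N-iodosuccinimide, O=C1CCC(=O)N1I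
Why: Electrophilic aromatic iodination is directed by the free hydroxyl, the strongest donor on the ring, to its only open ortho position (its para position carries a methoxy group), which fixes the site of the later aryl–alkyne bond.

Step 7
Reactants: 13 2-(benzyloxy)-6-iodo-3,4-dimethoxyphenol
Product: 14 3-(benzyloxy)-1-iodo-2,4,5-trimethoxybenzene
Conditions: MeI, K2CO3, acetone, reflux
Reagents that add atoms: iodomethane, CI
Why: Williamson O-methylation under mild carbonate conditions leaves the aryl iodide and the benzyl ether untouched.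

Step 8
Reactants: 14 3-(benzyloxy)-1-iodo-2,4,5-trimethoxybenzene; 15 propiolic acid
Product: 16 3-[3-(benzyloxy)-2,4,5-trimethoxyphenyl]prop-2-ynoic acid
Conditions: Pd(PPh3)4 (5 mol%), DBU (2.2 equiv), DMSO, 35 °C; then 1 M HCl
Reagents that add atoms: none
Why: Copper-free Sonogashira-type coupling of an aryl iodide with propiolic acid as its amidinium salt is known to stop at the arylpropiolic acid near room temperature, because decarboxylation needs a higher temperature.

Step 9
Reactants: 8 2,3,4,5-tetramethoxy-6-(trimethylsilyl)phenyl trifluoromethanesulfonate; 16 3-[3-(benzyloxy)-2,4,5-trimethoxyphenyl]prop-2-ynoic acid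
Product: 19 3-[3-(benzyloxy)-2,4,5-trimethoxyphenyl]-1-(2-hydroxy-3,4,5,6-tetramethoxyphenyl)prop-2-yn-1-one, via caesium 3-[3-(benzyloxy)-2,4,5-trimethoxyphenyl]prop-2-ynoate 17 (not isolated), via 3,4,5,6-tetramethoxybenzyne 18 (not isolated)
Conditions: 16, Cs2CO3 (0.5 equiv), MeOH, rt, then evaporate and dry in vacuo; 8 (1.5 equiv, added in portions), CsF, 4 Å MS, THF, 125 °C (sealed tube); then 1 M HCl, 0 °C
Reagents that add atoms: none
Why: Fluoride removes the silyl group of 8 and triflate departs to give aryne 18, the carboxylate oxygen of 17 adds to one aryne carbon, and the ortho aryl anion so formed attacks its own ester carbonyl through a four-membered alkoxide that collapses to the ortho-acyl phenoxide, so that C8a–O1 and C4a–C4 are made in one operation. The closest known reaction type is the formal insertion of arynes from ortho-silylaryl triflates into the C–O bond of carboxylic acids (an aryne-triggered anionic Fries-type 1,3-acyl shift) to give ortho-hydroxyaryl ketones. No ring closes and no stereocentre arises; the phenoxide is kept as its caesium salt in an aprotic medium and protonated cold, so the open-chain ynone should be isolated. The step needs no regiocontrol, because both aryne carbons have a methoxylated neighbour (C5 and C8) with a further methoxylated carbon beyond it (C6 and C7), which makes the two ends identical. It does need the acyl shift to outrun protonation of the aryl anion, and this is secured by the dry preformed caesium salt (no O–H donor present), by the molecular sieves and by the proximity of the carbonyl group. The benzyl ether keeps the only other phenolic oxygen from adding to the aryne.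

Step 10
Reactants: 19 3-[3-(benzyloxy)-2,4,5-trimethoxyphenyl]-1-(2-hydroxy-3,4,5,6-tetramethoxyphenyl)prop-2-yn-1-one
Product: 21 2-[3-(benzyloxy)-2,4,5-trimethoxyphenyl]-5,6,7,8-tetramethoxy-4H-chromen-4-one, via (E)-3-[3-(benzyloxy)-2,4,5-trimethoxyphenyl]-3-(diethylamino)-1-(2-hydroxy-3,4,5,6-tetramethoxyphenyl)prop-2-en-1-one 20 (not isolated)
Conditions: Et2NH (3 equiv), EtOH, 60 °C
Reagents that add atoms: none
Why: Conjugate addition of the secondary amine gives the β-amino enone, whose β-carbon the ortho-hydroxyl attacks in a 6-endo addition–elimination that expels the amine (amine-mediated oxa-Michael cyclisation of ortho-hydroxyaryl ynones), which shuts off the 5-exo path to the aurone.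

Step 11
Reactants: 21 2-[3-(benzyloxy)-2,4,5-trimethoxyphenyl]-5,6,7,8-tetramethoxy-4H-chromen-4-one
Product: 22 Agehoustin C, 2-(3-hydroxy-2,4,5-trimethoxyphenyl)-5,6,7,8-tetramethoxy-4H-chromen-4-one
Conditions: H2 (1 atm), 10% Pd/C, EtOAc/MeOH, rt, stopped when 21 is consumed
Reagents that add atoms: none
Why: Catalytic hydrogenolysis cleaves the benzyl–oxygen bond under balloon pressure, conditions under which aryl methyl ethers and the flavone C2=C3 bond are normally retained.

**Compound list**

1 | 1,2,3,4-tetramethoxybenzene | COc1ccc(OC)c(OC)c1OC | starting material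
2 | (2,3,4,5-tetramethoxyphenyl)lithium | [Li]c1cc(OC)c(OC)c(OC)c1OC | intermediate
3 | dimethyl (2,3,4,5-tetramethoxyphenyl)boronate | COB(OC)c1cc(OC)c(OC)c(OC)c1OC | intermediate
4 | 2,3,4,5-tetramethoxyphenol | Oc1cc(OC)c(OC)c(OC)c1OC | intermediate
5 | 2-bromo-3,4,5,6-tetramethoxyphenol | Oc1c(Br)c(OC)c(OC)c(OC)c1OC | intermediate
6 | (2-bromo-3,4,5,6-tetramethoxyphenoxy)trimethylsilane | C[Si](C)(C)Oc1c(Br)c(OC)c(OC)c(OC)c1OC | intermediate
7 | lithium 2,3,4,5-tetramethoxy-6-(trimethylsilyl)phenoxide | [Li]Oc1c([Si](C)(C)C)c(OC)c(OC)c(OC)c1OC | intermediate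
8 | 2,3,4,5-tetramethoxy-6-(trimethylsilyl)phenyl trifluoromethanesulfonate | COc1c(OC)c(OC)c([Si](C)(C)C)c(OS(=O)(=O)C(F)(F)F)c1OC | intermediate
9 | 2-hydroxy-3,4-dimethoxybenzaldehyde | O=Cc1ccc(OC)c(OC)c1O | starting material
10 | 2-(benzyloxy)-3,4-dimethoxybenzaldehyde | O=Cc1ccc(OC)c(OC)c1OCc1ccccc1 | intermediate
11 | 2-(benzyloxy)-3,4-dimethoxyphenyl formate | O=COc1ccc(OC)c(OC)c1OCc1ccccc1 | intermediate
12 | 2-(benzyloxy)-3,4-dimethoxyphenol | Oc1ccc(OC)c(OC)c1OCc1ccccc1 | intermediate
13 | 2-(benzyloxy)-6-iodo-3,4-dimethoxyphenol | Oc1c(I)cc(OC)c(OC)c1OCc1ccccc1 | intermediate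
14 | 3-(benzyloxy)-1-iodo-2,4,5-trimethoxybenzene | COc1c(I)cc(OC)c(OC)c1OCc1ccccc1 | intermediate
15 | propiolic acid (prop-2-ynoic acid) | C#CC(=O)O | starting material
16 | 3-[3-(benzyloxy)-2,4,5-trimethoxyphenyl]prop-2-ynoic acid | OC(=O)C#Cc1cc(OC)c(OC)c(OCc2ccccc2)c1OC | intermediate
17 | caesium 3-[3-(benzyloxy)-2,4,5-trimethoxyphenyl]prop-2-ynoate | [Cs+].[O-]C(=O)C#Cc1cc(OC)c(OC)c(OCc2ccccc2)c1OC | intermediate
18 | 3,4,5,6-tetramethoxybenzyne | COC1=C(OC)C(OC)=C(OC)C#C1 | intermediate
19 | 3-[3-(benzyloxy)-2,4,5-trimethoxyphenyl]-1-(2-hydroxy-3,4,5,6-tetramethoxyphenyl)prop-2-yn-1-one | COc1c(OC)c(OC)c(C(=O)C#Cc2cc(OC)c(OC)c(OCc3ccccc3)c2OC)c(O)c1OC | intermediate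
20 | (E)-3-[3-(benzyloxy)-2,4,5-trimethoxyphenyl]-3-(diethylamino)-1-(2-hydroxy-3,4,5,6-tetramethoxyphenyl)prop-2-en-1-one (drawn as E; the geometry is lost on ring closure) | CCN(CC)/C(c1cc(OC)c(OC)c(OCc2ccccc2)c1OC)=C/C(=O)c1c(O)c(OC)c(OC)c(OC)c1OC | intermediate
21 | 2-[3-(benzyloxy)-2,4,5-trimethoxyphenyl]-5,6,7,8-tetramethoxy-4H-chromen-4-one | COc1cc(-c2cc(=O)c3c(OC)c(OC)c(OC)c(OC)c3o2)c(OC)c(OCc2ccccc2)c1OC | intermediate
22 | Agehoustin C, 2-(3-hydroxy-2,4,5-trimethoxyphenyl)-5,6,7,8-tetramethoxy-4H-chromen-4-one | COc1cc(-c2cc(=O)c3c(OC)c(OC)c(OC)c(OC)c3o2)c(OC)c(O)c1OC | target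

**Step count and risks**

Total step count: 11 (steps 1–3 for ring A, steps 4–8 for ring B, steps 9–11 after the union).
Longest linear sequence: 8 steps (9 → 10 → 12 → 13 → 14 → 16 → 19 → 21 → 22).

Steps most likely to fail:

1. Step 9. The aryl anion may be protonated before the 1,3-acyl shift, which ends at the aryl ester. The propiolate may lose CO2 at the reaction temperature. The product phenoxide may add to the ynone in the flask without 6-endo/5-exo control, or to a second aryne. The fallback sets out from 4 and 14 and comes back at 21, so it also replaces step 10. Friedel–Crafts acetylation of 4 at its only free ring position (AcOH, BF3·OEt2, heat) should give 1-(2-hydroxy-3,4,5,6-tetramethoxyphenyl)ethan-1-one F1. Iodine–lithium exchange on 14 (n-BuLi, THF, −78 °C) should give [3-(benzyloxy)-2,4,5-trimethoxyphenyl]lithium F2, which DMF formylates to 3-(benzyloxy)-2,4,5-trimethoxybenzaldehyde F3. Claisen–Schmidt condensation of F1 with F3 (KOH, EtOH, rt) should give (E)-3-[3-(benzyloxy)-2,4,5-trimethoxyphenyl]-1-(2-hydroxy-3,4,5,6-tetramethoxyphenyl)prop-2-en-1-one F4. Oxidative cyclisation of F4 with catalytic iodine in DMSO at 120 °C should give 21.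

2. Step 8. The coupled acid may decarboxylate under palladium and base and couple a second time to the diarylalkyne, and oxidative addition into the electron-rich, ortho-methoxylated iodide may be slow. The fallback sets out from 14 and comes back at 16. Sonogashira coupling of 14 with trimethylsilylacetylene (PdCl2(PPh3)2, CuI, Et3N, 50 °C) should give {[3-(benzyloxy)-2,4,5-trimethoxyphenyl]ethynyl}trimethylsilane F5. Fluoride-mediated desilylative carboxylation of F5 (CsF, CO2 at 1 atm, DMSO, rt) then gives the caesium salt 17, and acidification gives 16.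

3. Step 2. The N-bromo reagent may oxidise the very electron-rich para-methoxyphenol (quinone formation with loss of a methyl group) in competition with ring bromination. The fallback sets out from 4 and comes back at 5. Acetylation (Ac2O, pyridine) should give 2,3,4,5-tetramethoxyphenyl acetate F6, which is far harder to oxidise. NBS in MeCN should brominate its single free ring position to 2-bromo-3,4,5,6-tetramethoxyphenyl acetate F7, and methanolysis (K2CO3, MeOH, rt) returns 5.

Further compounds
F1 | step 9 | 1-(2-hydroxy-3,4,5,6-tetramethoxyphenyl)ethan-1-one | CC(=O)c1c(O)c(OC)c(OC)c(OC)c1OC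
F2 | step 9 | [3-(benzyloxy)-2,4,5-trimethoxyphenyl]lithium | [Li]c1cc(OC)c(OC)c(OCc2ccccc2)c1OC
F3 | step 9 | 3-(benzyloxy)-2,4,5-trimethoxybenzaldehyde | O=Cc1cc(OC)c(OC)c(OCc2ccccc2)c1OC
F4 | step 9 | (E)-3-[3-(benzyloxy)-2,4,5-trimethoxyphenyl]-1-(2-hydroxy-3,4,5,6-tetramethoxyphenyl)prop-2-en-1-one | COc1c(OC)c(OC)c(C(=O)/C=C/c2cc(OC)c(OC)c(OCc3ccccc3)c2OC)c(O)c1OC
F5 | step 8 | {[3-(benzyloxy)-2,4,5-trimethoxyphenyl]ethynyl}trimethylsilane | C[Si](C)(C)C#Cc1cc(OC)c(OC)c(OCc2ccccc2)c1OC
F6 | step 2 | 2,3,4,5-tetramethoxyphenyl acetate | CC(=O)Oc1cc(OC)c(OC)c(OC)c1OC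
F7 | step 2 | 2-bromo-3,4,5,6-tetramethoxyphenyl acetate | CC(=O)Oc1c(Br)c(OC)c(OC)c(OC)c1OC
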